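**Retrosynthetic overview**
1. Ring D is closed last by intramolecular N-alkylation of the pyrrolidine nitrogen with a C4 mesylate, after Boc and MOM removal.
2. Ring C and the two adjacent centres C-4 (N-bearing, fully substituted) and C-5 come from one Pd-catalysed syn-carboamination of a trisubstituted cyclopentene with a (Z)-alkenyl bromide.
3. Fragment union is a Negishi sp3–sp2 coupling of an alkylzinc (fragment 2, ring E amino lactone) with a cyclopentenyl triflate (fragment 1, rings A/B).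
4. Fragment 1: enzymatic desymmetrisation of a meso cyclopentenediol, Johnson–Claisen/lactonisation (ring B), α-oxygenation then methylation, allylic oxidation, ethyl addition with 1,3-oxidative transposition, convex-face hydride, enol triflate.
5. Fragment 2: Ellman imine plus 2-silyloxy-3-methylfuran vinylogous Mannich reaction, then hydrogenation (ring E). Ring order: A (bought) → B → E → C → D.

Assumption: the target is taken exactly as the given SMILES; ring letters are A cyclopentane, B hydroxy lactone, C pyrrolidine, D azepane, E methyl lactone, and the A/B bicycle carries cyclopenta[b]furan locants (O1, C2, C3, C3a, C4, C5, C6, C6a).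

**Route**

Step 1
Reactants: 1 cis-cyclopent-4-ene-1,3-diol
Product: 2 cis-cyclopent-4-ene-1,3-diyl diacetate
Conditions: Ac2O, pyridine, DMAP (cat.), CH2Cl2, 0 °C to rt
Reagents that add atoms: acetic anhydride CC(=O)OC(C)=O
Why: DMAP-catalysed acetylation of both secondary alcohols gives the meso diester needed for enzymatic desymmetrisation.

Step 2
Reactants: 2 cis-cyclopent-4-ene-1,3-diyl diacetate
Product: 3 (1R,4S)-4-hydroxycyclopent-2-en-1-yl acetate
Conditions: electric eel acetylcholinesterase, NaH2PO4/Na2HPO4 buffer (pH 6.9), rt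
Reagents that add atoms: none
Why: Enzymatic desymmetrisation hydrolyses only one enantiotopic acetate of the meso diester, which fixes the absolute configuration of rings A and B.

Step 3
Reactants: 3 (1R,4S)-4-hydroxycyclopent-2-en-1-yl acetate
Product: 6 (3aS,6aR)-3,3a,6,6a-tetrahydro-2H-cyclopenta[b]furan-2-one, via Claisen ester 4 (not isolated), via hydroxy ester 5 (not isolated)
Conditions: MeC(OMe)3, 2-nitrophenol (cat.), xylene, 150 °C (sealed tube); then K2CO3, MeOH, rt; then 1 M HCl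
Reagents that add atoms: trimethyl orthoacetate COC(C)(OC)OC
Why: The Johnson–Claisen rearrangement delivers the acetate chain suprafacially to C-3a on the face of the departing oxygen (cis to the acetoxy group), and methanolysis of the acetate lets the cis hydroxy ester lactonise to the cis-fused ring B.

Step 4
Reactants: 6 (3aS,6aR)-3,3a,6,6a-tetrahydro-2H-cyclopenta[b]furan-2-one
Product: 7 (3R,3aR,6aR)-3-hydroxy-3,3a,6,6a-tetrahydro-2H-cyclopenta[b]furan-2-one
Conditions: KN(SiMe3)2, THF, −78 °C; 3-phenyl-2-(phenylsulfonyl)oxaziridine, −78 °C; H2O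
Reagents that add atoms: 3-phenyl-2-(phenylsulfonyl)oxaziridine O=S(=O)(N1OC1c1ccccc1)c1ccccc1
Why: Davis enolate hydroxylation occurs on the convex face of the cis-fused bicycle; this centre is made planar again in step 6, so its selectivity is not critical.

Step 5
Reactants: 7 (3R,3aR,6aR)-3-hydroxy-3,3a,6,6a-tetrahydro-2H-cyclopenta[b]furan-2-one
Product: 8 (3R,3aS,6aR)-3-(methoxymethoxy)-3,3a,6,6a-tetrahydro-2H-cyclopenta[b]furan-2-one
Conditions: MeOCH2Cl, iPr2NEt, CH2Cl2, 0 °C to rt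
Reagents that add atoms: chloromethyl methyl ether COCCl
Why: Methoxymethyl ether formation protects the alcohol so that the lactone can be enolised again.

Step 6
Reactants: 8 (3R,3aS,6aR)-3-(methoxymethoxy)-3,3a,6,6a-tetrahydro-2H-cyclopenta[b]furan-2-one
Product: 9 (3S,3aS,6aR)-3-(methoxymethoxy)-3-methyl-3,3a,6,6a-tetrahydro-2H-cyclopenta[b]furan-2-one
Conditions: LiN(iPr)2, THF, −78 °C; MeI, −78 to −40 °C
Reagents that add atoms: iodomethane CI
Why: Enolate alkylation of the planar α-alkoxy enolate takes place from the convex face, so methyl is exo and the oxygen endo, which is the C-3 configuration of the target.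

Step 7
Reactants: 9 (3S,3aS,6aR)-3-(methoxymethoxy)-3-methyl-3,3a,6,6a-tetrahydro-2H-cyclopenta[b]furan-2-one
Product: 10 (3S,3aS,6aS)-3-(methoxymethoxy)-3-methyl-3,3a-dihydro-2H-cyclopenta[b]furan-2,6(6aH)-dione
Conditions: Rh2(cap)4 (dirhodium tetracaprolactamate, 1 mol %), t-BuOOH (70% in H2O), K2CO3, CH2Cl2, rt
Reagents that add atoms: tert-butyl hydroperoxide CC(C)(C)OO
Why: Radical allylic C–H oxidation by tert-butylperoxyl should take the open allylic CH2 at C-6 in preference to the shielded ring-fusion C–H next to the quaternary C-3, giving the enone.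

Step 8
Reactants: 10 (3S,3aS,6aS)-3-(methoxymethoxy)-3-methyl-3,3a-dihydro-2H-cyclopenta[b]furan-2,6(6aH)-dione
Product: 11 (3S,3aS,6R,6aS)-6-ethyl-6-hydroxy-3-(methoxymethoxy)-3-methyl-3,3a,6,6a-tetrahydro-2H-cyclopenta[b]furan-2-one
Conditions: EtMgBr, LaCl3·2LiCl (0.3 equiv), THF, −78 °C; H2O
Reagents that add atoms: ethylmagnesium bromide CC[Mg]Br
Why: Lanthanum-assisted Grignard 1,2-addition to the enone carbonyl from the convex face outruns enolisation and attack on the lactone; the carbinol centre is lost again in step 9.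

Step 9
Reactants: 11 (3S,3aS,6R,6aS)-6-ethyl-6-hydroxy-3-(methoxymethoxy)-3-methyl-3,3a,6,6a-tetrahydro-2H-cyclopenta[b]furan-2-one
Product: 12 (3S,3aS,6aS)-6-ethyl-3-(methoxymethoxy)-3-methyl-3,3a-dihydro-2H-cyclopenta[b]furan-2,4(6aH)-dione
Conditions: (C5H5NH)[CrO3Cl] (pyridinium chlorochromate), 4 Å molecular sieves, CH2Cl2, rt
Reagents that add atoms: pyridinium chlorochromate [O-][Cr](=O)(=O)Cl.c1cc[nH+]cc1
Why: In the Dauben–Michno oxidative 1,3-transposition the tertiary allylic chromate ester shifts [3,3] to C-4 and is oxidised there, so oxygen moves to C-4 (the carbonyl oxygen comes from chromate, the old hydroxyl leaves as water) and ethyl stays on the alkene.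

Step 10
Reactants: 12 (3S,3aS,6aS)-6-ethyl-3-(methoxymethoxy)-3-methyl-3,3a-dihydro-2H-cyclopenta[b]furan-2,4(6aH)-dione
Product: 14 (3S,3aS,6R,6aR)-6-ethyl-3-(methoxymethoxy)-3-methyltetrahydro-2H-cyclopenta[b]furan-2,4(3H)-dione, via silyl enol ether 13 (not isolated)
Conditions: [(Ph3P)CuH]6 (5 mol %), PhMe2SiH, toluene, rt; then 1 M HCl, THF, 0 °C
Reagents that add atoms: none
Why: Copper hydride conjugate reduction delivers hydride to C-6 from the convex face, so ethyl ends up endo (cis to the lactone oxygen), and the neutral silyl enol ether avoids β-elimination of the lactone carboxylate.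

Step 11
Reactants: 14 (3S,3aS,6R,6aR)-6-ethyl-3-(methoxymethoxy)-3-methyltetrahydro-2H-cyclopenta[b]furan-2,4(3H)-dione
Product: 15 (3S,3aS,6R,6aR)-6-ethyl-3-(methoxymethoxy)-3-methyl-2-oxo-3,3a,6,6a-tetrahydro-2H-cyclopenta[b]furan-4-yl trifluoromethanesulfonate
Conditions: KN(SiMe3)2, THF, −78 °C; N-(5-chloropyridin-2-yl)bis(trifluoromethanesulfonyl)imide (Comins' reagent), −78 to −40 °C; H2O
Reagents that add atoms: N-(5-chloropyridin-2-yl)-1,1,1-trifluoro-N-(trifluoromethylsulfonyl)methanesulfonamide Clc1ccc(nc1)N(S(=O)(=O)C(F)(F)F)S(=O)(=O)C(F)(F)F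
Why: Kinetic deprotonation takes the open C-5 methylene and not the hindered ring-fusion C–H (the lactone has no α-hydrogen), and O-triflation then gives the C4=C5 enol triflate regioselectively.

Step 12
Reactants: 16 propane-1,3-diol
Product: 17 3-(benzyloxy)propan-1-ol
Conditions: NaH (1 equiv), THF, 0 °C; BnBr, Bu4NI (cat.), rt (diol in excess)
Reagents that add atoms: benzyl bromide BrCc1ccccc1
Why: Williamson monobenzylation of the symmetrical diol differentiates its two ends.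

Step 13
Reactants: 17 3-(benzyloxy)propan-1-ol
Product: 18 3-(benzyloxy)propanal
Conditions: Dess–Martin periodinane, NaHCO3, CH2Cl2, rt
Reagents that add atoms: none
Why: Dess–Martin oxidation of the primary alcohol stops cleanly at the aldehyde.

Step 14
Reactants: 18 3-(benzyloxy)propanal; 19 (R)-2-methylpropane-2-sulfinamide
Product: 20 (R,E)-N-[3-(benzyloxy)propylidene]-2-methylpropane-2-sulfinamide
Conditions: CuSO4 (anhydrous), CH2Cl2, rt
Reagents that add atoms: none
Why: Ellman condensation gives the (E)-N-sulfinyl aldimine whose sulfur centre later controls the C–N stereocentre.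

Step 15
Reactants: 21 3-methylfuran-2(5H)-one
Product: 22 triisopropyl[(3-methylfuran-2-yl)oxy]silane
Conditions: iPr3SiOTf, Et3N, CH2Cl2, 0 °C
Reagents that add atoms: triisopropylsilyl trifluoromethanesulfonate CC(C)[Si](OS(=O)(=O)C(F)(F)F)(C(C)C)C(C)C
Why: O-silylation of the butenolide dienolate gives the 2-silyloxyfuran nucleophile.

Step 16
Reactants: 20 (R,E)-N-[3-(benzyloxy)propylidene]-2-methylpropane-2-sulfinamide; 22 triisopropyl[(3-methylfuran-2-yl)oxy]silane
Product: 23 (R)-N-[(1S)-3-(benzyloxy)-1-[(2S)-4-methyl-5-oxo-2,5-dihydrofuran-2-yl]propyl]-2-methylpropane-2-sulfinamide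
Conditions: Me3SiOTf (0.2 equiv), CH2Cl2, −78 °C; aq. NaHCO3
Reagents that add atoms: none
Why: In this vinylogous Mukaiyama–Mannich reaction (open transition state) the furan C-5 attacks the s-cis sulfinyl imine on the face anti to the tert-butyl group, which sets the (S) amine carbon, and the Diels–Alder-like approach usual for silyloxyfurans gives the syn (threo) relation to the new (S) lactone carbon; the minor diastereomer is removed by chromatography.

Step 17
Reactants: 23 (R)-N-[(1S)-3-(benzyloxy)-1-[(2S)-4-methyl-5-oxo-2,5-dihydrofuran-2-yl]propyl]-2-methylpropane-2-sulfinamide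
Product: 25 tert-butyl N-[(1S)-3-(benzyloxy)-1-[(2S)-4-methyl-5-oxo-2,5-dihydrofuran-2-yl]propyl]carbamate, via amine hydrochloride 24 (not isolated)
Conditions: HCl (4 M in dioxane), MeOH, 0 °C; evaporate; Boc2O, NaHCO3, THF–H2O, 0 °C
Reagents that add atoms: di-tert-butyl dicarbonate CC(C)(C)OC(=O)OC(=O)OC(C)(C)C
Why: Acidic methanolysis removes the sulfinyl group, and the amine stays protonated until Boc2O is present, so carbamate formation outruns O-to-N acyl shift onto the butenolide.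

Step 18
Reactants: 25 tert-butyl N-[(1S)-3-(benzyloxy)-1-[(2S)-4-methyl-5-oxo-2,5-dihydrofuran-2-yl]propyl]carbamate
Product: 26 tert-butyl N-[(1S)-3-hydroxy-1-[(2S,4S)-4-methyl-5-oxooxolan-2-yl]propyl]carbamate
Conditions: H2 (1 atm), 10% Pd/C, EtOAc–EtOH, rt
Reagents that add atoms: none
Why: Heterogeneous hydrogenation adds hydrogen to the butenolide face opposite the side chain, which gives the cis (2S,4S) methyl lactone, and the benzyl ether is cleaved in the same operation.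

Step 19
Reactants: 26 tert-butyl N-[(1S)-3-hydroxy-1-[(2S,4S)-4-methyl-5-oxooxolan-2-yl]propyl]carbamate
Product: 27 tert-butyl N-[(1S)-3-iodo-1-[(2S,4S)-4-methyl-5-oxooxolan-2-yl]propyl]carbamate
Conditions: I2, PPh3, imidazole, CH2Cl2, 0 °C
Reagents that add atoms: iodine II
Why: Appel-type iodination converts the primary alcohol into the iodide and leaves carbamate and lactone untouched.

Step 20
Reactants: 18 3-(benzyloxy)propanal
Product: 28 [(4,4-dibromobut-3-en-1-yl)oxy]methylbenzene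
Conditions: CBr4, PPh3, CH2Cl2, 0 °C
Reagents that add atoms: tetrabromomethane BrC(Br)(Br)Br
Why: Corey–Fuchs (Ramirez) dibromo-olefination converts the aldehyde into the 1,1-dibromoalkene.

Step 21
Reactants: 28 [(4,4-dibromobut-3-en-1-yl)oxy]methylbenzene
Product: 29 [(3Z)-4-bromobut-3-en-1-yl]oxymethylbenzene
Conditions: Bu3SnH, Pd(PPh3)4 (4 mol %), toluene, rt
Reagents that add atoms: none
Why: Palladium-catalysed hydrogenolysis with the tin hydride removes the more accessible bromine trans to the chain and gives the (Z)-bromoalkene; the geometry is lost later on hydrogenation.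

Step 22
Reactants: 27 tert-butyl N-[(1S)-3-iodo-1-[(2S,4S)-4-methyl-5-oxooxolan-2-yl]propyl]carbamate; 15 (3S,3aS,6R,6aR)-6-ethyl-3-(methoxymethoxy)-3-methyl-2-oxo-3,3a,6,6a-tetrahydro-2H-cyclopenta[b]furan-4-yl trifluoromethanesulfonate
Product: 31 tert-butyl N-[(1S)-3-[(3S,3aS,6R,6aR)-6-ethyl-3-(methoxymethoxy)-3-methyl-2-oxo-3,3a,6,6a-tetrahydro-2H-cyclopenta[b]furan-4-yl]-1-[(2S,4S)-4-methyl-5-oxooxolan-2-yl]propyl]carbamate, via alkylzinc iodide 30 (not isolated)
Conditions: Zn dust (activated with Me3SiCl and BrCH2CH2Br), DMF, rt; then 15, Pd2(dba)3 (2.5 mol %), SPhos (10 mol %), 40 °C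
Reagents that add atoms: none
Why: In this Negishi coupling zinc inserts into the primary C–I bond (carbamate N–H and lactone tolerated) and the alkylzinc couples with the enol triflate at C-4 without touching any stereocentre, which joins fragment 2 to fragment 1.

Step 23
Reactants: 31 tert-butyl N-[(1S)-3-[(3S,3aS,6R,6aR)-6-ethyl-3-(methoxymethoxy)-3-methyl-2-oxo-3,3a,6,6a-tetrahydro-2H-cyclopenta[b]furan-4-yl]-1-[(2S,4S)-4-methyl-5-oxooxolan-2-yl]propyl]carbamate; 29 [(3Z)-4-bromobut-3-en-1-yl]oxymethylbenzene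
Product: 32 tert-butyl (3S,3aS,4R,5R,5'S,6R,6aR)-5-[(1Z)-4-(benzyloxy)but-1-en-1-yl]-6-ethyl-3-(methoxymethoxy)-3-methyl-5'-[(2S,4S)-4-methyl-5-oxooxolan-2-yl]-2-oxohexahydro-2H-spiro[cyclopenta[b]furan-4,2'-pyrrolidine]-1'-carboxylate
Conditions: Pd(OAc)2 (5 mol %), Dpe-phos (10 mol %), Cs2CO3, 1,4-dioxane, 100 °C
Reagents that add atoms: none
Why: Proposed new method: a palladium-catalysed syn-carboamination of a trisubstituted ring alkene that makes an α-tertiary amine — oxidative addition of 29 to zerovalent palladium and carbamate deprotonation give an alkenyl(amido)palladium complex, the cyclopentene inserts into the Pd–N bond suprafacially on its convex face (anti to the C-6 ethyl group and to ring B), and C(sp3)–C(sp2) reductive elimination with retention places nitrogen at C-4 and the butenyl chain at C-5 cis, closing ring C and setting both centres; the (S) substituent next to nitrogen reinforces this face because the usual 2,5-cis preference of N-Boc substrates (substituent pseudoaxial to avoid allylic 1,3-strain with Boc) leads to the same isomer, the hemilabile wide-bite-angle Dpe-phos opens the site needed for insertion of the hindered alkene yet keeps reductive elimination faster than β-hydride elimination towards C-6, and Cs2CO3 spares the lactones; the closest known reaction type is the Pd-catalysed carboamination of N-Boc pent-4-enylamines with aryl or alkenyl bromides, established for terminal, 1,1-disubstituted and cyclic 1,2-disubstituted alkenes but not for a trisubstituted ring alkene.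

Step 24
Reactants: 32 tert-butyl (3S,3aS,4R,5R,5'S,6R,6aR)-5-[(1Z)-4-(benzyloxy)but-1-en-1-yl]-6-ethyl-3-(methoxymethoxy)-3-methyl-5'-[(2S,4S)-4-methyl-5-oxooxolan-2-yl]-2-oxohexahydro-2H-spiro[cyclopenta[b]furan-4,2'-pyrrolidine]-1'-carboxylate
Product: 33 tert-butyl (3S,3aS,4R,5R,5'S,6R,6aR)-6-ethyl-5-(4-hydroxybutyl)-3-(methoxymethoxy)-3-methyl-5'-[(2S,4S)-4-methyl-5-oxooxolan-2-yl]-2-oxohexahydro-2H-spiro[cyclopenta[b]furan-4,2'-pyrrolidine]-1'-carboxylate
Conditions: H2 (1 atm), 10% Pd/C, EtOAc–EtOH, rt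
Reagents that add atoms: none
Why: Catalytic hydrogenation saturates the disubstituted side-chain alkene and cleaves the benzyl ether while Boc, MOM and both lactones stay intact.

Step 25
Reactants: 33 tert-butyl (3S,3aS,4R,5R,5'S,6R,6aR)-6-ethyl-5-(4-hydroxybutyl)-3-(methoxymethoxy)-3-methyl-5'-[(2S,4S)-4-methyl-5-oxooxolan-2-yl]-2-oxohexahydro-2H-spiro[cyclopenta[b]furan-4,2'-pyrrolidine]-1'-carboxylate
Product: 34 tert-butyl (3S,3aS,4R,5R,5'S,6R,6aR)-6-ethyl-3-(methoxymethoxy)-3-methyl-5-{4-[(methylsulfonyl)oxy]butyl}-5'-[(2S,4S)-4-methyl-5-oxooxolan-2-yl]-2-oxohexahydro-2H-spiro[cyclopenta[b]furan-4,2'-pyrrolidine]-1'-carboxylate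
Conditions: MsCl, Et3N, CH2Cl2, 0 °C
Reagents that add atoms: methanesulfonyl chloride CS(=O)(=O)Cl
Why: Mesylation activates the primary alcohol as the leaving group for ring D closure.

Step 26
Reactants: 34 tert-butyl (3S,3aS,4R,5R,5'S,6R,6aR)-6-ethyl-3-(methoxymethoxy)-3-methyl-5-{4-[(methylsulfonyl)oxy]butyl}-5'-[(2S,4S)-4-methyl-5-oxooxolan-2-yl]-2-oxohexahydro-2H-spiro[cyclopenta[b]furan-4,2'-pyrrolidine]-1'-carboxylate
Product: 36 CNP0260919.3, via amino mesylate salt 35 (not isolated)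
Conditions: CF3CO2H–CH2Cl2–H2O (10:10:1), rt; evaporate; K2CO3, MeCN, 60 °C
Reagents that add atoms: none
Why: Acid removes the Boc and MOM groups, and the freed secondary amine then displaces the primary mesylate in an intramolecular SN2 N-alkylation (7-exo-tet) that closes ring D without touching any stereocentre.

**Compound list**
1 | cis-cyclopent-4-ene-1,3-diol (meso) | C1[C@@H](O)C=C[C@H]1O | starting material
2 | cis-cyclopent-4-ene-1,3-diyl diacetate (meso) | C1[C@@H](OC(C)=O)C=C[C@H]1OC(C)=O | intermediate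
3 | (1R,4S)-4-hydroxycyclopent-2-en-1-yl acetate | C1[C@@H](OC(C)=O)C=C[C@H]1O | intermediate
4 | methyl 2-[(1S,5R)-5-(acetyloxy)cyclopent-2-en-1-yl]acetate (not isolated) | C1[C@@H](OC(C)=O)[C@@H](CC(=O)OC)C=C1 | intermediate
5 | methyl 2-[(1S,5R)-5-hydroxycyclopent-2-en-1-yl]acetate (not isolated) | C1[C@@H](O)[C@@H](CC(=O)OC)C=C1 | intermediate
6 | (3aS,6aR)-3,3a,6,6a-tetrahydro-2H-cyclopenta[b]furan-2-one | C1[C@H]2OC(=O)C[C@H]2C=C1 | intermediate
7 | (3R,3aR,6aR)-3-hydroxy-3,3a,6,6a-tetrahydro-2H-cyclopenta[b]furan-2-one (OH on the convex face) | C1[C@H]2OC(=O)[C@H](O)[C@H]2C=C1 | intermediate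
8 | (3R,3aS,6aR)-3-(methoxymethoxy)-3,3a,6,6a-tetrahydro-2H-cyclopenta[b]furan-2-one | C1[C@H]2OC(=O)[C@H](OCOC)[C@H]2C=C1 | intermediate
9 | (3S,3aS,6aR)-3-(methoxymethoxy)-3-methyl-3,3a,6,6a-tetrahydro-2H-cyclopenta[b]furan-2-one (methyl exo) | C1[C@H]2OC(=O)[C@@](C)(OCOC)[C@H]2C=C1 | intermediate
10 | (3S,3aS,6aS)-3-(methoxymethoxy)-3-methyl-3,3a-dihydro-2H-cyclopenta[b]furan-2,6(6aH)-dione | O=C1[C@H]2OC(=O)[C@@](C)(OCOC)[C@H]2C=C1 | intermediate
11 | (3S,3aS,6R,6aS)-6-ethyl-6-hydroxy-3-(methoxymethoxy)-3-methyl-3,3a,6,6a-tetrahydro-2H-cyclopenta[b]furan-2-one | CC[C@]1(O)[C@H]2OC(=O)[C@@](C)(OCOC)[C@H]2C=C1 | intermediate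
12 | (3S,3aS,6aS)-6-ethyl-3-(methoxymethoxy)-3-methyl-3,3a-dihydro-2H-cyclopenta[b]furan-2,4(6aH)-dione | CCC1=CC(=O)[C@H]2[C@@H]1OC(=O)[C@@]2(C)OCOC | intermediate
13 | (3S,3aS,6R,6aR)-4-{[dimethyl(phenyl)silyl]oxy}-6-ethyl-3-(methoxymethoxy)-3-methyl-3,3a,6,6a-tetrahydro-2H-cyclopenta[b]furan-2-one (not isolated) | CC[C@H]1[C@H]2OC(=O)[C@@](C)(OCOC)[C@H]2C(O[Si](C)(C)c2ccccc2)=C1 | intermediate
14 | (3S,3aS,6R,6aR)-6-ethyl-3-(methoxymethoxy)-3-methyltetrahydro-2H-cyclopenta[b]furan-2,4(3H)-dione | CC[C@H]1[C@H]2OC(=O)[C@@](C)(OCOC)[C@H]2C(=O)C1 | intermediate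
15 | (3S,3aS,6R,6aR)-6-ethyl-3-(methoxymethoxy)-3-methyl-2-oxo-3,3a,6,6a-tetrahydro-2H-cyclopenta[b]furan-4-yl trifluoromethanesulfonate | CC[C@H]1[C@H]2OC(=O)[C@@](C)(OCOC)[C@H]2C(OS(=O)(=O)C(F)(F)F)=C1 | intermediate
16 | propane-1,3-diol | OCCCO | starting material
17 | 3-(benzyloxy)propan-1-ol | OCCCOCc1ccccc1 | intermediate
18 | 3-(benzyloxy)propanal | O=CCCOCc1ccccc1 | intermediate
19 | (R)-2-methylpropane-2-sulfinamide | CC(C)(C)[S@@](=O)N | starting material
20 | (R,E)-N-[3-(benzyloxy)propylidene]-2-methylpropane-2-sulfinamide | CC(C)(C)[S@@](=O)/N=C/CCOCc1ccccc1 | intermediate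
21 | 3-methylfuran-2(5H)-one | CC1=CCOC1=O | starting material
22 | triisopropyl[(3-methylfuran-2-yl)oxy]silane | Cc1ccoc1O[Si](C(C)C)(C(C)C)C(C)C | intermediate
23 | (R)-N-[(1S)-3-(benzyloxy)-1-[(2S)-4-methyl-5-oxo-2,5-dihydrofuran-2-yl]propyl]-2-methylpropane-2-sulfinamide | CC(C)(C)[S@@](=O)N[C@@H](CCOCc1ccccc1)[C@@H]1C=C(C)C(=O)O1 | intermediate
24 | (5S)-5-[(1S)-1-amino-3-(benzyloxy)propyl]-3-methylfuran-2(5H)-one hydrochloride (not isolated) | [Cl-].[NH3+][C@@H](CCOCc1ccccc1)[C@@H]1C=C(C)C(=O)O1 | intermediate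
25 | tert-butyl N-[(1S)-3-(benzyloxy)-1-[(2S)-4-methyl-5-oxo-2,5-dihydrofuran-2-yl]propyl]carbamate | CC(C)(C)OC(=O)N[C@@H](CCOCc1ccccc1)[C@@H]1C=C(C)C(=O)O1 | intermediate
26 | tert-butyl N-[(1S)-3-hydroxy-1-[(2S,4S)-4-methyl-5-oxooxolan-2-yl]propyl]carbamate | CC(C)(C)OC(=O)N[C@@H](CCO)[C@@H]1C[C@H](C)C(=O)O1 | intermediate
27 | tert-butyl N-[(1S)-3-iodo-1-[(2S,4S)-4-methyl-5-oxooxolan-2-yl]propyl]carbamate | CC(C)(C)OC(=O)N[C@@H](CCI)[C@@H]1C[C@H](C)C(=O)O1 | intermediate
28 | [(4,4-dibromobut-3-en-1-yl)oxy]methylbenzene | BrC(Br)=CCCOCc1ccccc1 | intermediate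
29 | [(3Z)-4-bromobut-3-en-1-yl]oxymethylbenzene | Br/C=C\CCOCc1ccccc1 | intermediate
30 | [(3S)-3-[(tert-butoxycarbonyl)amino]-3-[(2S,4S)-4-methyl-5-oxooxolan-2-yl]propyl](iodo)zinc (not isolated) | CC(C)(C)OC(=O)N[C@@H](CC[Zn]I)[C@@H]1C[C@H](C)C(=O)O1 | intermediate
31 | tert-butyl N-[(1S)-3-[(3S,3aS,6R,6aR)-6-ethyl-3-(methoxymethoxy)-3-methyl-2-oxo-3,3a,6,6a-tetrahydro-2H-cyclopenta[b]furan-4-yl]-1-[(2S,4S)-4-methyl-5-oxooxolan-2-yl]propyl]carbamate | CC[C@H]1[C@H]2OC(=O)[C@@](C)(OCOC)[C@H]2C(CC[C@@H]([C@@H]3C[C@H](C)C(=O)O3)NC(=O)OC(C)(C)C)=C1 | intermediate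
32 | tert-butyl (3S,3aS,4R,5R,5'S,6R,6aR)-5-[(1Z)-4-(benzyloxy)but-1-en-1-yl]-6-ethyl-3-(methoxymethoxy)-3-methyl-5'-[(2S,4S)-4-methyl-5-oxooxolan-2-yl]-2-oxohexahydro-2H-spiro[cyclopenta[b]furan-4,2'-pyrrolidine]-1'-carboxylate | CC[C@H]1[C@H]2OC(=O)[C@@](C)(OCOC)[C@H]2[C@@]2(CC[C@@H]([C@@H]3C[C@H](C)C(=O)O3)N2C(=O)OC(C)(C)C)[C@@H]1/C=C\CCOCc1ccccc1 | intermediate
33 | tert-butyl (3S,3aS,4R,5R,5'S,6R,6aR)-6-ethyl-5-(4-hydroxybutyl)-3-(methoxymethoxy)-3-methyl-5'-[(2S,4S)-4-methyl-5-oxooxolan-2-yl]-2-oxohexahydro-2H-spiro[cyclopenta[b]furan-4,2'-pyrrolidine]-1'-carboxylate | CC[C@H]1[C@H]2OC(=O)[C@@](C)(OCOC)[C@H]2[C@@]2(CC[C@@H]([C@@H]3C[C@H](C)C(=O)O3)N2C(=O)OC(C)(C)C)[C@@H]1CCCCO | intermediate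
34 | tert-butyl (3S,3aS,4R,5R,5'S,6R,6aR)-6-ethyl-3-(methoxymethoxy)-3-methyl-5-{4-[(methylsulfonyl)oxy]butyl}-5'-[(2S,4S)-4-methyl-5-oxooxolan-2-yl]-2-oxohexahydro-2H-spiro[cyclopenta[b]furan-4,2'-pyrrolidine]-1'-carboxylate | CC[C@H]1[C@H]2OC(=O)[C@@](C)(OCOC)[C@H]2[C@@]2(CC[C@@H]([C@@H]3C[C@H](C)C(=O)O3)N2C(=O)OC(C)(C)C)[C@@H]1CCCCOS(C)(=O)=O | intermediate
35 | 4-[(3S,3aS,4R,5R,5'S,6R,6aR)-6-ethyl-3-hydroxy-3-methyl-5'-[(2S,4S)-4-methyl-5-oxooxolan-2-yl]-2-oxohexahydro-2H-spiro[cyclopenta[b]furan-4,2'-pyrrolidin]-5-yl]butyl methanesulfonate trifluoroacetate (not isolated) | CC[C@H]1[C@H]2OC(=O)[C@@](C)(O)[C@H]2[C@@]2(CC[C@@H]([C@@H]3C[C@H](C)C(=O)O3)N2)[C@@H]1CCCCOS(C)(=O)=O.OC(=O)C(F)(F)F | intermediate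
36 | CNP0260919.3 (rings A to E) | CC[C@H]1[C@H]2OC(=O)[C@@](C)(O)[C@H]2[C@]23CC[C@@H]([C@@H]4C[C@H](C)C(=O)O4)N2CCCC[C@H]13 | target

**Totals and risks**

Total step count: 26. Longest linear sequence: 16 steps (steps 1 to 11, then 22 to 26).

The three steps most likely to fail are step 7, step 23 and step 26.

Step 7 may oxidise the ring-fusion C–H or give regioisomeric enones. The fallback puts oxygen at C-4 directly and brings ethyl in by conjugate addition; it sets out from 9 and comes back at 12. Epoxidation of 9 on the convex face (mCPBA, CH2Cl2) gives the exo epoxide F1. Opening at the less hindered C-5 with PhSeNa [(PhSe)2, NaBH4, EtOH] gives the hydroxy selenide F2, and oxidative syn-elimination (H2O2, THF) gives the allylic alcohol F3. MnO2 (CH2Cl2) gives the C-4 enone F4. Copper-catalysed conjugate addition of EtMgBr (CuBr·SMe2, Me3SiCl, THF, −78 °C) gives the silyl enol ether F5, and Saegusa–Ito oxidation [Pd(OAc)2, MeCN] returns 12.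

Step 23 is the proposed new reaction; insertion of the hindered alkene may lose to N-alkenylation or β-hydride elimination. The fallback uses known chemistry only (kinetic formylation, enol triflate Negishi coupling, intramolecular aza-Michael addition, Wittig olefination); it sets out from ketone 14, uses zinc reagent 30, and comes back at 32. Kinetic formylation of 14 [LiN(SiMe3)2, THF, −78 °C; CF3CH2OCHO] gives the 5-formyl enol F6. O-Triflation (Tf2O, 2,6-di-tert-butylpyridine, CH2Cl2, −78 °C) gives the triflyloxy enal F7. Negishi coupling of F7 with 30 [Pd2(dba)3, SPhos, DMF, 40 °C] gives the side-chain enal F8. Reversible intramolecular aza-Michael addition of the carbamate (KOtBu 10 mol %, THF, 0 °C) closes ring C from the convex face and, after equilibration of the formyl-bearing carbon to the isomer trans to ethyl, gives the spiro aldehyde F9. Wittig olefination of F9 with Ph3P=CHCH2CH2OBn [from (3-benzyloxypropyl)triphenylphosphonium bromide, NaN(SiMe3)2, THF, −78 °C] gives the (Z)-alkene 32.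

Step 26 may be slow because the hindered amine must close a seven-membered ring by SN2, with lactam formation onto ring E as a competitor. The fallback closes ring D by reductive amination instead; it sets out from 33 and comes back at 36. Dess–Martin oxidation of 33 (CH2Cl2, NaHCO3) gives the Boc aldehyde F10. CF3CO2H–CH2Cl2–H2O removes Boc and MOM, and the amino aldehyde closes to the cyclic iminium trifluoroacetate F11 (not isolated), which NaBH(OAc)3 reduces in the same flask to 36.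

Further compounds
F1 | step 7 | exo 4,5-epoxide of 9 | C1[C@H]2OC(=O)[C@@](C)(OCOC)[C@H]2[C@@H]2O[C@H]12
F2 | step 7 | trans 4-hydroxy-5-(phenylselanyl) derivative from F1 | C1[C@H]2OC(=O)[C@@](C)(OCOC)[C@H]2[C@H](O)[C@H]1[Se]c1ccccc1
F3 | step 7 | 4-exo-hydroxy-5,6-ene allylic alcohol | O[C@@H]1C=C[C@H]2OC(=O)[C@@](C)(OCOC)[C@@H]12
F4 | step 7 | C-4 enone without ethyl (6-unsubstituted analogue of 12) | O=C1C=C[C@H]2OC(=O)[C@@](C)(OCOC)[C@@H]12
F5 | step 7 | 4-(trimethylsilyloxy)-4,5-ene with 6-exo-ethyl | CC[C@@H]1[C@H]2OC(=O)[C@@](C)(OCOC)[C@H]2C(O[Si](C)(C)C)=C1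
F6 | step 23 | 5-formyl enol of ketone 14 (4-hydroxy-4,5-ene-5-carbaldehyde) | CC[C@H]1[C@H]2OC(=O)[C@@](C)(OCOC)[C@H]2C(O)=C1C=O
F7 | step 23 | 4-triflyloxy-4,5-ene-5-carbaldehyde | CC[C@H]1[C@H]2OC(=O)[C@@](C)(OCOC)[C@H]2C(OS(=O)(=O)C(F)(F)F)=C1C=O
F8 | step 23 | 5-formyl analogue of 31 (tetrasubstituted enal) | CC[C@H]1[C@H]2OC(=O)[C@@](C)(OCOC)[C@H]2C(CC[C@@H]([C@@H]3C[C@H](C)C(=O)O3)NC(=O)OC(C)(C)C)=C1C=O
F9 | step 23 | N-Boc spiro-pyrrolidine 5-carbaldehyde (formyl cis to N and trans to ethyl) | CC[C@H]1[C@H]2OC(=O)[C@@](C)(OCOC)[C@H]2[C@@]2(CC[C@@H]([C@@H]3C[C@H](C)C(=O)O3)N2C(=O)OC(C)(C)C)[C@@H]1C=O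
F10 | step 26 | 5-(4-oxobutyl) aldehyde from 33 | CC[C@H]1[C@H]2OC(=O)[C@@](C)(OCOC)[C@H]2[C@@]2(CC[C@@H]([C@@H]3C[C@H](C)C(=O)O3)N2C(=O)OC(C)(C)C)[C@@H]1CCCC=O
F11 | step 26 | ring D iminium trifluoroacetate (not isolated) | CC[C@H]1[C@H]2OC(=O)[C@@](C)(O)[C@H]2[C@]23CC[C@@H]([C@@H]4C[C@H](C)C(=O)O4)[N+]2=CCCC[C@H]13.[O-]C(=O)C(F)(F)F
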